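It is tempting, when a catalysed reaction slows, to look at the target piling up, but in a single flask target and time rise together, so the green run by itself does not tell the two apart.

| flask | starting material | free catalyst | target | time |
|---|---|---|---|---|
| green | 0.800 M | 0.0240 M |  |  |
| amber | 0.400 M | 0.0240 M |  |  |
| grey | 0.800 M | 0.0360 M |  |  |
| ochre | 0.400 M | 0.0240 M |  |  |
| blue | 0.800 M | 0.0240 M | 0.640 M | 110 min |

- green run (time / min: [starting material] / M): 4.9: 0.7554; 15: 0.6838; 28: 0.6128; 45: 0.5416; 64: 0.4871; 86: 0.4415; 110: 0.3977
- amber run (time / min: [starting material] / M): 4.9: 0.3783; 15: 0.3395; 28: 0.3053; 45: 0.2734; 64: 0.2456; 86: 0.2204; 110: 0.2008
- grey run (time / min: [starting material] / M): 4.9: 0.7327; 15: 0.6285; 28: 0.5422; 45: 0.4601; 64: 0.4000; 86: 0.3500; 110: 0.3142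
- ochre run (time / min: [starting material] / M): 4.9: 0.3790; 15: 0.3407; 28: 0.3084; 45: 0.2687; 64: 0.2433; 86: 0.2208; 110: 0.1989

(each reading ± 0.002 M)

- the power of [free catalyst] that the first rate follows, about the charge of the green run; measure it at two percent of starting material made into target
- the power of [starting material] that the first rate follows, about the charge of the green run; measure it at two percent of starting material made into target (one fixed amount of target, the same in the runs compared)
- the amber run starts with 0.400 M less of starting material than the green run, and with no target. Compared where both hold the same amount of starting material, once fifteen percent of what the amber run was charged with has turned into target, is the amber run faster, slower or alike (within a tenth)?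
- starting material in the blue run at 110 min, as a share of the starting material charged

- Overall: starting material -> target, with free catalyst as catalyst.
- Constant volume, constant temperature.
- An order is taken over about fifteen percent of the charge, up and down.

Two chemists dispute the blue run, which is charged like the green run but starts with target already present.

The target chemist holds that target holds back the free catalyst (product inhibition). She reads the specific rate, the loss per minute per unit of starting material, over the last stretch of the green run, from 86 min to 110 min. It comes to 0.00435 /min, with 0.402 M of target made by the end. The blue run starts with 0.640 M of target, more than that, so she keeps this specific rate for the whole 110 min and expects 61.9% of the charge left.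

The clock chemist, who made the forecast, answers with a quantity I call the clock loss, L: the natural logarithm of the charge over what remains at a given time, here for the green run at 110 min, 0.699. For a fixed catalyst charge, if the rate is proportional to starting material and the slowdown follows time, L does not depend on the charge of starting material.

The amber run gives 0.689 and the ochre run 0.699, each with a scatter near 0.00996. Yet the amber run has made about half of the green run's target, 0.199 M. Under her view the amber run should pull ahead of the green run in clock loss, but the two stand close. She keeps one region: the green run taken by itself, where target and time rise together.

The forecast says “the slowdown follows time, not target”, and gives orders of 1.15 in free catalyst and 1 in starting material, the amber run faster, and 49.8% left in the blue run. My own use of L gives 49.7% for the blue run, close to the forecast's figure. The forecast fails if the blue run comes out near 61.9%.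

    2 free catalyst ⇌ catalyst dimer, settled at all times (8.360 /M)
    free catalyst + starting material → target + free catalyst (0.9000 /M/min)
    2 free catalyst → 2 spent catalyst (0.9780 /M/min)
    free catalyst + impurity → spent catalyst

The blue run keeps 50.0% of its charge at 110 min, below the target chemist's figure; the orders come out at 1.3 in free catalyst and 1.1 in starting material, and the amber run is faster. The green run, with no target at the start, reached half of its charge turned at 110 min, the time asked of the blue run. The blue run's clock loss is 0.693, against 0.699 read from the green run. The ochre run, charged with 0.400 M, also had half turned at 110 min, a clock loss of 0.693.

The readings were computed on assumed constants; the scatter is artificial.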